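Plan
- **Enabling feature.** The ten-membered ring is numbered C1 (ketone), C2, C3 (carbinol), C4 (methyl), C5, C6 (lactone O), C7, C8 (ester O), C9, C10 (methyl); C11–C13 belong to the butenolide. The C1 carbonyl, the C3 hydroxyl and the cis C4–C5 oxirane (oxide of a Z alkene) are what remains when the C1–C5 bond of a cis-fused 1-hydroxy bicyclo[5.3.0]decane is cut heterolytically with a leaving group on C4 next to an oxygen on C3.
- **Cuts, in order.** Oxirane oxygen; C1–C5 re-joined (Grob retron) to a 5-7-5 epoxy alcohol; C8–O acyl and C13–O acetyl; C5–C6 (vinylogous Michael); C1–C10 (alkenyllithium plus enone); C8–C9 (bromoallylation); C7–C8 and C11–C12 (carbomagnesiation, CO2).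
- **Forward order of rings.** The butenolide is made first. The cyclopentenone enters as a chiral block. The seven-membered ring closes through C5–C6. The ten-membered ring appears when the shared bond is cut.
- **Stereochemistry.** C1 comes from (S)-4-hydroxycyclopentenone. C8 comes from a catalytic asymmetric bromoallylation (made as the R epimer, inverted on esterification). C6 is set by allylic strain at C8 during ring closure. C10 is set by hydrogenation anti to two silyl ethers. C3 is set by convex-face epoxidation. C4/C5 are set by hydroxyl-directed peracid epoxidation.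
- **Design point.** An oxirane fused to the cyclopentane holds its C4–O bond only about 60–100° away from C1–C5, so it cannot fragment in a concerted way. The oxirane is therefore placed trans to C6, and bromide inverts C4 in the flask. The real leaving group then sits cis to C6 and antiperiplanar to C1–C5.

Key step: step 23

Remark on notation: in the tricycles β is the face that carries the C1 oxygen and α the opposite face.
Remark on chemistry: both enantiomers of the oxazoline–sulfonamide ligand are taken to be accessible, so the sense of induction in step 4 can be chosen.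

Step 1
Reactants: 1 but-2-yne-1,4-diol; 2 vinylmagnesium bromide
Product: 4 3-(hydroxymethyl)-4-vinylfuran-2(5H)-one, via alkenylmagnesium chelate 3 (not isolated)
Conditions: 2 (3.5 equiv), THF–toluene, 80 °C; CO2 (gas), 0 °C; 2 M HCl
Reagents that add atoms: carbon dioxide O=C=O
Why: Alkoxide-directed anti carbomagnesiation of a propargylic alcohol should put the vinyl group on C7 and magnesium on C11 cis to the C6 alkoxide, so that carboxylation and acid lactonisation can give only the 6,12-butenolide, and the symmetry of 1 leaves no regiochemical choice.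

Step 2
Reactants: 4 3-(hydroxymethyl)-4-vinylfuran-2(5H)-one
Product: 5 3-[(tert-butyldiphenylsilyloxy)methyl]-4-vinylfuran-2(5H)-one
Conditions: t-BuPh2SiCl, imidazole, CH2Cl2, 0 °C
Reagents that add atoms: tert-butylchlorodiphenylsilane CC(C)(C)[Si](Cl)(c1ccccc1)c1ccccc1
Why: Standard silylation of the only hydroxyl; the bulky, acid-stable silyl ether has to outlast steps 3 to 15.

Step 3
Reactants: 5 3-[(tert-butyldiphenylsilyloxy)methyl]-4-vinylfuran-2(5H)-one
Product: 6 4-[(tert-butyldiphenylsilyloxy)methyl]-5-oxo-2,5-dihydrofuran-3-carbaldehyde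
Conditions: OsO4 (2 mol %), NaIO4, 2,6-lutidine, dioxane–H2O, rt
Reagents that add atoms: sodium periodate [Na+].[O-]I(=O)(=O)=O (source of the aldehyde oxygen, passed on through OsO4)
Why: Lemieux–Johnson cleavage should take the monosubstituted vinyl group only, because the tetrasubstituted ring alkene is electron-poor and hindered.

Step 4
Reactants: 6 4-[(tert-butyldiphenylsilyloxy)methyl]-5-oxo-2,5-dihydrofuran-3-carbaldehyde; 7 2,3-dibromopropene
Product: 9 (R)-4-(3-bromo-1-hydroxybut-3-enyl)-3-[(tert-butyldiphenylsilyloxy)methyl]furan-2(5H)-one, via trimethylsilyl ether 8 (not isolated)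
Conditions: CrBr3 (10 mol %), chiral oxazoline–sulfonamide ligand (11 mol %, enantiomer giving R), Et3N (20 mol %), Co(C32H16N8) (cobalt phthalocyanine, 1 mol %), Mn, Me3SiCl, LiCl, THF, 0 °C; 1 M HCl
Reagents that add atoms: chlorotrimethylsilane C[Si](C)(C)Cl (stays in 8 only)
Why: Catalytic asymmetric Nozaki–Hiyama–Kishi 2-haloallylation of a non-enolisable aldehyde, in which the chromium-bound ligand sets C8; the R alcohol (8-epi with respect to the target) is chosen on purpose because it steers steps 13 and 14 and is inverted in step 21.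

Step 5
Reactants: 9 (R)-bromo homoallylic alcohol
Product: 10 (R)-4-[3-bromo-1-(tert-butyldimethylsilyloxy)but-3-enyl]-3-[(tert-butyldiphenylsilyloxy)methyl]furan-2(5H)-one
Conditions: t-BuMe2SiOTf, 2,6-lutidine, CH2Cl2, −78 °C
Reagents that add atoms: tert-butyldimethylsilyl triflate CC(C)(C)[Si](C)(C)OS(=O)(=O)C(F)(F)F
Why: Silyl triflate silylation of a hindered secondary alcohol under conditions too weakly basic to touch the acidic C6 hydrogens.

Step 6
Reactants: 10 bis-silyl butenolide
Product: 11 2-(triisopropylsilyloxy)furan carrying the C13 silyloxymethyl group at position 3 and the (R)-3-bromo-1-(silyloxy)but-3-enyl chain at position 4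
Conditions: i-Pr3SiOTf, Et3N, CH2Cl2, 0 °C
Reagents that add atoms: triisopropylsilyl triflate CC(C)[Si](C(C)C)(C(C)C)OS(=O)(=O)C(F)(F)F
Why: Soft enolisation of the butenolide to the aromatic 2-silyloxyfuran masks the lactone carbonyl and the acidic C6–H against the organolithium chemistry of step 10.

Step 7
Reactants: 12 (S)-4-hydroxycyclopent-2-enone
Product: 13 (S)-4-(triethylsilyloxy)cyclopent-2-enone
Conditions: Et3SiCl, imidazole, CH2Cl2, 0 °C
Reagents that add atoms: chlorotriethylsilane CC[Si](Cl)(CC)CC
Why: Standard silylation; the triethylsilyl ether blocks one face of the enone and can later be removed beside tert-butyl-substituted silyl ethers.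

Step 8
Reactants: 13 (S)-4-(triethylsilyloxy)cyclopent-2-enone
Product: 14 trans-3-methyl-4-(triethylsilyloxy)-1-(trimethylsilyloxy)cyclopent-1-ene (3S,4S)
Conditions: MeLi (2.2 equiv), CuI (1.1 equiv), Et2O, 0 °C; 13, Me3SiCl, −78 °C
Reagents that add atoms: lithium dimethylcuprate [Li+].C[Cu-]C; chlorotrimethylsilane C[Si](C)(C)Cl
Why: Chlorosilane-accelerated cuprate conjugate addition, anti to the silyl ether, brings in C15 and stores the enolate as a regiodefined silyl enol ether.

Step 9
Reactants: 14 silyl enol ether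
Product: 15 (S)-3-methyl-4-(triethylsilyloxy)cyclopent-2-enone (carbonyl = C1, alkene = C5=C4, carbinol = C3)
Conditions: Pd(OAc)2 (10 mol %), O2 (1 atm), DMSO, 40 °C
Reagents that add atoms: none
Why: Saegusa–Ito dehydrogenation restores the enone with the methyl group now on the β-carbon (C4); the stereocentre made in step 8 disappears and C3 is untouched.

Step 10
Reactants: 11 bromoalkenyl silyloxyfuran; 15 (S)-3-methyl-4-(triethylsilyloxy)cyclopent-2-enone
Product: 18 coupled cyclopentene with C1 and C3 triethylsilyl ethers cis to each other, C10=C14 methylene and intact silyloxyfuran, via alkenyllithium 16 (not isolated), via lithium alkoxide 17 (not isolated)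
Conditions: 11, t-BuLi (2.0 equiv), Et2O, −78 °C; 15, −78 °C; Et3SiOTf, −78 → −20 °C
Reagents that add atoms: triethylsilyl triflate CC[Si](CC)(CC)OS(=O)(=O)C(F)(F)F; tert-butyllithium [Li]C(C)(C)C (lithium in 16 and 17 only)
Why: Bromine–lithium exchange followed by 1,2-addition of the alkenyllithium to the β-substituted enone from the face opposite the C3 silyl ether should set C1 (C1–O cis to C3–O), and the tertiary alkoxide is silylated in the flask because the free doubly allylic alcohol would ionise easily.

Step 11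
Reactants: 18 coupled bis(triethylsilyl) ether
Product: 19 butenolide with free C3 allylic alcohol (C1 OTES, C8 OTBS and C13 OTBDPS retained)
Conditions: HF·pyridine, pyridine, THF, 0 °C
Reagents that add atoms: none
Why: Buffered fluoride desilylation follows the order of lability silyl ketene acetal > secondary triethylsilyl > tertiary and tert-butyl-substituted silyl ethers, so the butenolide and the C3 alcohol should be released alone.

Step 12
Reactants: 19 allylic alcohol
Product: 20 4-alkenyl-2-methyl-4-(triethylsilyloxy)cyclopent-2-enone tethered to the butenolide (C3 ketone, C4=C5, quaternary C1)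
Conditions: MnO2, CH2Cl2, rt
Reagents that add atoms: none
Why: Neutral allylic alcohol oxidation gives the enone whose β-carbon is C5; the C3 stereocentre has served its purpose and is erased.

Step 13
Reactants: 20 enone butenolide
Product: 22 tricyclic enol triflate (1β-OTES, 5βH, 6βH, 8β-OTBS, 13-OTBDPS, 10(14)-methylene, 3-triflyloxy-3-ene, 7(11)-en-6,12-olide), via lithium enolate 21 (not isolated)
Conditions: LiN(SiMe3)2 (1.1 equiv), THF, −78 → −30 °C; PhNTf2, −78 → 0 °C
Reagents that add atoms: N-phenylbis(trifluoromethanesulfonimide) O=S(=O)(N(c1ccccc1)S(=O)(=O)C(F)(F)F)C(F)(F)F; lithium hexamethyldisilazide [Li]N([Si](C)(C)C)[Si](C)(C)C (lithium in 21 only)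
Why: Intramolecular vinylogous Michael addition of the lithium dienolate (γ-carbon C6, the α-carbon being fully substituted) to C5, then O-triflation of the regiodefined enolate: the tether through C10 forces the cis fusion at C1/C5, and allylic 1,3-strain (H8 eclipsing the C11 side chain, OTBS and C9 on opposite faces of the furanolate) lets C5 reach C6 only from the C9 face, which sets C6.

Step 14
Reactants: 22 tricyclic enol triflate
Product: 23 10β-methyl enol triflate (10αH)
Conditions: H2 (1 atm), RhCl(PPh3)3 (10 mol %), benzene, rt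
Reagents that add atoms: none
Why: Homogeneous hydrogenation with RhCl(PPh3)3 is selective for the 1,1-disubstituted alkene over the tetrasubstituted ones, and hydrogen should arrive from the α-face because the β-face is covered by the C1 and C8 silyl ethers, which sets C10.

Step 15
Reactants: 23 10β-methyl enol triflate
Product: 24 1β-(triethylsilyloxy)-8β-(tert-butyldimethylsilyloxy)-13-(tert-butyldiphenylsilyloxy)guaia-3,7(11)-dien-6,12-olide (5βH, 6βH, 10β-methyl)
Conditions: Pd(OAc)2 (5 mol %), PPh3 (10 mol %), HCO2H, Et3N, DMF, 50 °C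
Reagents that add atoms: none
Why: Palladium-catalysed formate reduction of an enol triflate gives the C3=C4 alkene without touching a stereocentre, and the buffered amine cannot harm C6, which in the 8-epi series is the strain-free epimer.

Step 16
Reactants: 24 tris-silyl ether
Product: 25 1β,8β,13-trihydroxyguaia-3,7(11)-dien-6,12-olide
Conditions: 48 % aq HF, MeCN, 0 °C → rt
Reagents that add atoms: none
Why: Acidic fluoride cleaves all three silyl ethers in one operation and avoids basic conditions that would deprotonate C6.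

Step 17
Reactants: 25 triol
Product: 26 13-acetoxy-1β,8β-dihydroxyguaia-3,7(11)-dien-6,12-olide
Conditions: Ac2O (1.1 equiv), 2,4,6-collidine, CH2Cl2, −20 °C
Reagents that add atoms: acetic anhydride CC(=O)OC(C)=O
Why: Kinetic acetylation distinguishes the primary allylic C13 hydroxyl from the hindered secondary C8 and the tertiary C1 hydroxyls.

Step 18
Reactants: 27 citraconic anhydride
Product: 28 4-methylfuran-2(5H)-one
Conditions: NaBH4, THF, 0 °C; 6 M HCl
Reagents that add atoms: none
Why: Borohydride reduction of this unsymmetrical maleic anhydride goes mainly to the carbonyl next to the methyl-bearing carbon, the other carbonyl being deactivated by the vinylogous donor effect of the methyl group, and acid closes the lactone; the minor 3-methyl isomer is removed by distillation.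

Step 19
Reactants: 28 4-methylfuran-2(5H)-one
Product: 29 sodium (Z)-4-hydroxy-3-methylbut-2-enoate
Conditions: NaOH (1.0 equiv), H2O–MeOH, rt; freeze-dry
Reagents that add atoms: sodium hydroxide [Na+].[OH-]
Why: Saponification keeps the Z geometry imposed by the ring, and the salt cannot relactonise while it stays basic.

Step 20
Reactants: 29 sodium (Z)-4-hydroxy-3-methylbut-2-enoate
Product: 31 (Z)-4-acetoxy-3-methylbut-2-enoic acid, via disodium salt 30 (not isolated)
Conditions: NaH (1.05 equiv), DMF, 0 °C; Ac2O (1.1 equiv), 0 °C; cold 1 M HCl to pH 3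
Reagents that add atoms: acetic anhydride CC(=O)OC(C)=O; sodium hydride [Na+].[H-] (sodium in 30 only)
Why: The alkoxide of the dianion is far more nucleophilic than the carboxylate, so O-acetylation precedes any mixed-anhydride formation that could lead back to the lactone, and cold acidification frees the Z acetoxy acid.

Step 21
Reactants: 26 13-acetate (8β-OH); 31 (Z)-4-acetoxy-3-methylbut-2-enoic acid
Product: 32 13-acetoxy-8α-[(Z)-4-acetoxy-3-methylbut-2-enoyloxy]-1β-hydroxyguaia-3,7(11)-dien-6,12-olide (8S)
Conditions: PPh3, DIAD, toluene, 0 °C → rt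
Reagents that add atoms: none
Why: Mitsunobu esterification displaces the activated C8 oxygen by the carboxylate with inversion (SN2 next to the electron-poor alkene, attack from the open α-face past H10), which installs the ester and corrects C8 to S in one step while the tertiary C1 hydroxyl is inert.

Step 22
Reactants: 32 diester alkene
Product: 33 3β,4β-epoxy-1β-hydroxy diester (oxirane cis to the C1 hydroxyl and H5, trans to C6)
Conditions: mCPBA, NaHCO3, CH2Cl2, 0 °C
Reagents that add atoms: 3-chloroperbenzoic acid OOC(=O)c1cccc(Cl)c1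
Why: Peracid epoxidation picks the only electron-rich alkene and should occur on the convex β-face, anti to the C5–C6 bond and syn to the homoallylic C1 hydroxyl (Henbest effect), which sets C3.

Step 23
Reactants: 33 3β,4β-epoxy-1β-hydroxy diester
Product: 36 1-oxo-3-hydroxy-4Z-cyclodecene butenolide diester (3S, 6R, 8S, 10S), via magnesium alkoxide 34 (not isolated), via C4 bromide 35 (not isolated)
Conditions: MeMgBr (1.0 equiv), CH2Cl2–Et2O, −78 °C; MgBr2·OEt2 (3 equiv), −78 → 0 °C; pH 7 phosphate buffer
Reagents that add atoms: magnesium dibromide etherate [Mg+2].[Br-].[Br-].CCOCC (bromine and magnesium in 35 only); methylmagnesium bromide C[Mg]Br (magnesium in 34 and 35 only)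
Why: Proposed new method: MeMgBr turns the C1 hydroxyl into its bromomagnesium alkoxide, MgBr2 binds the oxirane oxygen on the convex face and bromide opens the tertiary C4–O bond with inversion, so that 35 carries C4–Br on the face of C6 and, with the C3 oxygen pseudo-equatorial, antiperiplanar to C1–C5; push from the C1 alkoxide then breaks C1–C5 as bromide leaves, giving the C1 carbonyl, the C4=C5 double bond and a C3 magnesium alkoxide that is protonated on work-up. The closest known reactions are the Grob (Wharton) fragmentation of fused γ-halo or γ-sulfonyloxy alkoxides to medium-ring enones, the epoxy-alcohol fragmentation of bridged tertiary alcohols and the opening of trisubstituted epoxides by MgBr2 at the tertiary carbon; only their coupling in one flask is new. No ring closes by bond formation: the ten-membered ring is the perimeter of the bicyclo[5.3.0]decane and appears when the shared bond is cut. No new stereocentre arises, C3, C6, C8 and C10 are untouched, and the Z geometry follows from the cis relation of Br and C6, which leaves C3 and C6 on the same side of the new alkene when Br–C4–C5–C1 are coplanar. The step needs fragmentation to beat return to the epoxide, hydride shift and loss of HBr: return is reversible and harmless, H3 is syn to bromine and cannot migrate, migration of C2 would make a cyclobutane, and the weakly basic magnesium alkoxide spares H6 and the allylic acetates.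

Step 24
Reactants: 36 hydroxy cyclodecenone diester
Product: 37 CNP0232076.1 (3S,4R,5S,6S,8S,10S)
Conditions: mCPBA, Na2HPO4, CH2Cl2, 0 °C
Reagents that add atoms: 3-chloroperbenzoic acid OOC(=O)c1cccc(Cl)c1
Why: Henbest epoxidation of the Z allylic alcohol: allylic 1,3-strain keeps H3 in the alkene plane and the hydroxyl near 120°, so the hydrogen-bonded peracid attacks the face syn to O3 and anti to the lactone oxygen on C6, giving the threo (ring-trans) epoxy alcohol of the target, as peracids do with medium-ring Z allylic alcohols where vanadium catalysts tend to the opposite isomer.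

Compound list
1 | but-2-yne-1,4-diol | OCC#CCO | starting material
2 | vinylmagnesium bromide | C=C[Mg]Br | starting material
3 | alkenylmagnesium chelate (vinyl and Mg trans) | C=C/C(CO[Mg]Br)=C(/[Mg]Br)CO[Mg]Br | intermediate
4 | 3-(hydroxymethyl)-4-vinylfuran-2(5H)-one | OCC1=C(COC1=O)C=C | intermediate
5 | 3-[(tert-butyldiphenylsilyloxy)methyl]-4-vinylfuran-2(5H)-one | CC(C)(C)[Si](c1ccccc1)(c2ccccc2)OCC3=C(COC3=O)C=C | intermediate
6 | 4-[(tert-butyldiphenylsilyloxy)methyl]-5-oxo-2,5-dihydrofuran-3-carbaldehyde | CC(C)(C)[Si](c1ccccc1)(c2ccccc2)OCC3=C(COC3=O)C=O | intermediate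
7 | 2,3-dibromopropene | C=C(Br)CBr | starting material
8 | trimethylsilyl ether of 9 | CC(C)(C)[Si](c1ccccc1)(c2ccccc2)OCC3=C(COC3=O)[C@H](O[Si](C)(C)C)CC(Br)=C | intermediate
9 | (R)-bromo homoallylic alcohol | CC(C)(C)[Si](c1ccccc1)(c2ccccc2)OCC3=C(COC3=O)[C@H](O)CC(Br)=C | intermediate
10 | C8 tert-butyldimethylsilyl ether | CC(C)(C)[Si](c1ccccc1)(c2ccccc2)OCC3=C(COC3=O)[C@H](O[Si](C)(C)C(C)(C)C)CC(Br)=C | intermediate
11 | 2-(triisopropylsilyloxy)furan | CC(C)(C)[Si](c1ccccc1)(c2ccccc2)OCc3c(O[Si](C(C)C)(C(C)C)C(C)C)occ3[C@H](O[Si](C)(C)C(C)(C)C)CC(Br)=C | intermediate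
12 | (S)-4-hydroxycyclopent-2-enone | O=C1C[C@H](O)C=C1 | starting material
13 | (S)-4-(triethylsilyloxy)cyclopent-2-enone | O=C1C[C@H](O[Si](CC)(CC)CC)C=C1 | intermediate
14 | trans silyl enol ether | C[Si](C)(C)OC1=C[C@H](C)[C@@H](O[Si](CC)(CC)CC)C1 | intermediate
15 | (S)-3-methyl-4-(triethylsilyloxy)cyclopent-2-enone | O=C1C[C@H](O[Si](CC)(CC)CC)C(C)=C1 | intermediate
16 | alkenyllithium | CC(C)(C)[Si](c1ccccc1)(c2ccccc2)OCc3c(O[Si](C(C)C)(C(C)C)C(C)C)occ3[C@H](O[Si](C)(C)C(C)(C)C)CC([Li])=C | intermediate
17 | lithium alkoxide | CC(C)(C)[Si](c1ccccc1)(c2ccccc2)OCc3c(O[Si](C(C)C)(C(C)C)C(C)C)occ3[C@H](O[Si](C)(C)C(C)(C)C)CC(=C)[C@@]4(O[Li])C[C@H](O[Si](CC)(CC)CC)C(C)=C4 | intermediate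
18 | coupled bis(triethylsilyl) ether | CC(C)(C)[Si](c1ccccc1)(c2ccccc2)OCc3c(O[Si](C(C)C)(C(C)C)C(C)C)occ3[C@H](O[Si](C)(C)C(C)(C)C)CC(=C)[C@@]4(O[Si](CC)(CC)CC)C[C@H](O[Si](CC)(CC)CC)C(C)=C4 | intermediate
19 | C3 allylic alcohol butenolide | CC(C)(C)[Si](c1ccccc1)(c2ccccc2)OCC3=C(COC3=O)[C@H](O[Si](C)(C)C(C)(C)C)CC(=C)[C@@]4(O[Si](CC)(CC)CC)C[C@H](O)C(C)=C4 | intermediate
20 | enone butenolide | CC(C)(C)[Si](c1ccccc1)(c2ccccc2)OCC3=C(COC3=O)[C@H](O[Si](C)(C)C(C)(C)C)CC(=C)[C@@]4(O[Si](CC)(CC)CC)CC(=O)C(C)=C4 | intermediate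
21 | tricyclic lithium enolate | CC(C)(C)[Si](c1ccccc1)(c2ccccc2)OCC3=C4[C@H](O[Si](C)(C)C(C)(C)C)CC(=C)[C@@]5(O[Si](CC)(CC)CC)CC(O[Li])=C(C)[C@H]5[C@H]4OC3=O | intermediate
22 | tricyclic enol triflate | CC(C)(C)[Si](c1ccccc1)(c2ccccc2)OCC3=C4[C@H](O[Si](C)(C)C(C)(C)C)CC(=C)[C@@]5(O[Si](CC)(CC)CC)CC(OS(=O)(=O)C(F)(F)F)=C(C)[C@H]5[C@H]4OC3=O | intermediate
23 | 10β-methyl enol triflate | CC(C)(C)[Si](c1ccccc1)(c2ccccc2)OCC3=C4[C@H](O[Si](C)(C)C(C)(C)C)C[C@H](C)[C@@]5(O[Si](CC)(CC)CC)CC(OS(=O)(=O)C(F)(F)F)=C(C)[C@H]5[C@H]4OC3=O | intermediate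
24 | tris-silyl guaia-3,7(11)-dien-6,12-olide | CC(C)(C)[Si](c1ccccc1)(c2ccccc2)OCC3=C4[C@H](O[Si](C)(C)C(C)(C)C)C[C@H](C)[C@@]5(O[Si](CC)(CC)CC)CC=C(C)[C@H]5[C@H]4OC3=O | intermediate
25 | 1β,8β,13-triol | OCC1=C2[C@H](O)C[C@H](C)[C@@]3(O)CC=C(C)[C@H]3[C@H]2OC1=O | intermediate
26 | 13-acetate, 1β,8β-diol | CC(=O)OCC1=C2[C@H](O)C[C@H](C)[C@@]3(O)CC=C(C)[C@H]3[C@H]2OC1=O | intermediate
27 | citraconic anhydride | CC1=CC(=O)OC1=O | starting material
28 | 4-methylfuran-2(5H)-one | CC1=CC(=O)OC1 | intermediate
29 | sodium (Z)-4-hydroxy-3-methylbut-2-enoate | [Na+].[O-]C(=O)/C=C(/C)CO | intermediate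
30 | disodium alkoxide carboxylate | [Na+].[Na+].[O-]C(=O)/C=C(/C)C[O-] | intermediate
31 | (Z)-4-acetoxy-3-methylbut-2-enoic acid | OC(=O)/C=C(/C)COC(C)=O | intermediate
32 | 8α-ester 13-acetate alkene | CC(=O)OCC1=C2[C@@H](OC(=O)/C=C(/C)COC(C)=O)C[C@H](C)[C@@]3(O)CC=C(C)[C@H]3[C@H]2OC1=O | intermediate
33 | 3β,4β-epoxy-1β-hydroxy diester (key precursor) | CC(=O)OCC1=C2[C@@H](OC(=O)/C=C(/C)COC(C)=O)C[C@H](C)[C@@]3(O)C[C@@H]4O[C@]4(C)[C@H]3[C@H]2OC1=O | intermediate
34 | C1 bromomagnesium alkoxide of 33 | CC(=O)OCC1=C2[C@@H](OC(=O)/C=C(/C)COC(C)=O)C[C@H](C)[C@@]3(O[Mg]Br)C[C@@H]4O[C@]4(C)[C@H]3[C@H]2OC1=O | intermediate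
35 | 4α-bromo 1β,3β-bis(bromomagnesium alkoxide) | CC(=O)OCC1=C2[C@@H](OC(=O)/C=C(/C)COC(C)=O)C[C@H](C)[C@@]3(O[Mg]Br)C[C@H](O[Mg]Br)[C@@](C)(Br)[C@H]3[C@H]2OC1=O | intermediate
36 | 1-oxo-3-hydroxy-4Z-cyclodecene butenolide diester (key product) | CC(=O)OCC1=C2[C@@H](OC(=O)/C=C(/C)COC(C)=O)C[C@H](C)C(=O)C[C@H](O)/C(C)=C\[C@H]2OC1=O | intermediate
37 | CNP0232076.1 | CC(=O)OCC1=C2[C@@H](OC(=O)/C=C(/C)COC(C)=O)C[C@H](C)C(=O)C[C@H](O)[C@@]3(C)O[C@H]3[C@H]2OC1=O | target

Total step count: 24. Longest linear sequence: 18 (steps 1–6, 10–17, 21–24).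

Steps most likely to fail

1. Step 23.
   - **What may go wrong.** The tertiary bromide may ionise and lose a proton, or the activated oxirane may rearrange, faster than the C1–C5 bond breaks. The liberated enone may also re-close across the ring under the Lewis acid.
   - **Fallback (known chemistry, sets out from 25, returns at 36).** The fragmentation is run on base-tolerant silyl ethers with an isolated bromide.
     - TESCl and imidazole give the 8,13-bis(triethylsilyl) ether F1.
     - mCPBA gives the 3β,4β-epoxide F2.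
     - MgBr2·OEt2 at −40 °C with a cold quench gives the isolated bromohydrin F3.
     - t-BuMe2SiOTf and 2,6-lutidine at −78 °C cap the secondary hydroxyl to give the C3 silyl ether F4.
     - A classical alkoxide-triggered Grob fragmentation (KN(SiMe3)2, 1.0 equiv, THF, −78 → 0 °C) gives the cyclodecenone F5.
     - PPTS in MeOH frees the 8,13-diol F6.
     - Ac2O and collidine give the 13-acetate F7.
     - Mitsunobu coupling with 31 gives the C3-silylated diester F8.
     - HF·pyridine removes the last silyl group to give 36.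

2. Step 13.
   - **What may go wrong.** The dienolate may attack through its α-carbon, may expel silanolate from C13 or C8, or may fail to close the seven-membered ring before proton exchange.
   - **Fallback (sets out from 20, returns at 22).** The metal dienolate is replaced by a neutral nucleophile.
     - t-BuMe2SiOTf and Et3N at −78 °C convert the butenolide into the 2-silyloxyfuran F9; the neopentyl C2 position of the enone is slow to enolise.
     - A catalytic amount of the same silyl triflate then drives an intramolecular vinylogous Mukaiyama–Michael addition to the tricyclic silyl enol ether F10.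
     - CsF and PhNTf2 in DME convert F10 into 22.

3. Step 21.
   - **What may go wrong.** The oxyphosphonium ion may eliminate toward C9, or may be attacked with partial retention at the hindered carbinol.
   - **Fallback (sets out from 26, returns at 32).** Inversion is achieved by redox.
     - Dess–Martin periodinane gives the C8 ketone F11.
     - Luche reduction (NaBH4, CeCl3·7H2O, MeOH, −78 °C), with hydride arriving away from the C13 side chain, gives the 8α-alcohol F12.
     - F12 is acylated with 31 under 2-methyl-6-nitrobenzoic anhydride and catalytic DMAP to give 32.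

Further compounds
F1 | step 23 | 8,13-bis(triethylsilyl) ether of 25 | CC[Si](CC)(CC)OCC1=C2[C@H](O[Si](CC)(CC)CC)C[C@H](C)[C@@]3(O)CC=C(C)[C@H]3[C@H]2OC1=O
F2 | step 23 | 3β,4β-epoxide of F1 | CC[Si](CC)(CC)OCC1=C2[C@H](O[Si](CC)(CC)CC)C[C@H](C)[C@@]3(O)C[C@@H]4O[C@]4(C)[C@H]3[C@H]2OC1=O
F3 | step 23 | 4α-bromo-1β,3β-diol | CC[Si](CC)(CC)OCC1=C2[C@H](O[Si](CC)(CC)CC)C[C@H](C)[C@@]3(O)C[C@H](O)[C@@](C)(Br)[C@H]3[C@H]2OC1=O
F4 | step 23 | C3 tert-butyldimethylsilyl ether of F3 | CC[Si](CC)(CC)OCC1=C2[C@H](O[Si](CC)(CC)CC)C[C@H](C)[C@@]3(O)C[C@H](O[Si](C)(C)C(C)(C)C)[C@@](C)(Br)[C@H]3[C@H]2OC1=O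
F5 | step 23 | tris-silyl 1-oxo-4Z-cyclodecene butenolide | CC[Si](CC)(CC)OCC1=C2[C@H](O[Si](CC)(CC)CC)C[C@H](C)C(=O)C[C@H](O[Si](C)(C)C(C)(C)C)/C(C)=C\[C@H]2OC1=O
F6 | step 23 | 8,13-diol, C3 silyl ether | OCC1=C2[C@H](O)C[C@H](C)C(=O)C[C@H](O[Si](C)(C)C(C)(C)C)/C(C)=C\[C@H]2OC1=O
F7 | step 23 | 13-acetate, C3 silyl ether | CC(=O)OCC1=C2[C@H](O)C[C@H](C)C(=O)C[C@H](O[Si](C)(C)C(C)(C)C)/C(C)=C\[C@H]2OC1=O
F8 | step 23 | C3-silylated diester | CC(=O)OCC1=C2[C@@H](OC(=O)/C=C(/C)COC(C)=O)C[C@H](C)C(=O)C[C@H](O[Si](C)(C)C(C)(C)C)/C(C)=C\[C@H]2OC1=O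
F9 | step 13 | 2-(tert-butyldimethylsilyloxy)furan enone | CC(C)(C)[Si](c1ccccc1)(c2ccccc2)OCc3c(O[Si](C)(C)C(C)(C)C)occ3[C@H](O[Si](C)(C)C(C)(C)C)CC(=C)[C@@]4(O[Si](CC)(CC)CC)CC(=O)C(C)=C4
F10 | step 13 | tricyclic silyl enol ether | CC(C)(C)[Si](c1ccccc1)(c2ccccc2)OCC3=C4[C@H](O[Si](C)(C)C(C)(C)C)CC(=C)[C@@]5(O[Si](CC)(CC)CC)CC(O[Si](C)(C)C(C)(C)C)=C(C)[C@H]5[C@H]4OC3=O
F11 | step 21 | C8 ketone | CC(=O)OCC1=C2C(=O)C[C@H](C)[C@@]3(O)CC=C(C)[C@H]3[C@H]2OC1=O
F12 | step 21 | 8α-alcohol (8S) | CC(=O)OCC1=C2[C@@H](O)C[C@H](C)[C@@]3(O)CC=C(C)[C@H]3[C@H]2OC1=O
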